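**Early split.** The ratio that matters here is the split: target made per cross product made. Target made is target plus half the side product, since each side product holds one spent target. Both steps use starting material, so on the steps thought possible the split follows partner over second substrate, whatever the starting material. The first amber reading, divided by that charged ratio, gives a selectivity factor of 2.39.

| flask | starting material | partner | second substrate | remark | time |
|---|---|---|---|---|---|
| blue | 0.050 M | 0.030 M | 0.050 M | run made earlier |  |
| ochre | 0.050 M | 0.030 M | 0.070 M | run made earlier |  |
| amber | 0.050 M | 0.030 M | 0.11 M | run made earlier |  |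
| Friday's | 0.050 M (fed, over 1.50 h) | 0.0300 M | 0.0500 M | a stirred flask in which starting material is dosed at a steady rate over 1.50 h without added volume, worked up at 1.5 h | 1.5 h |
| Thursday's | 0.050 M | 0.0300 M | 0.0500 M (fed, over 1.50 h) | a stirred flask in which second substrate is dosed at a steady rate over 1.50 h without added volume, worked up at 1.5 h | 1.5 h |
| Saturday's | 0.050 M | 0.0300 M | 0.0500 M | a closed flask charged with all of it at once and left for 1.5 h | 1.5 h |
| Monday's | 0.050 M | 0.0300 M | 0.0500 M | a single well-mixed tank run continuously and read at steady state, 1.5 h in it on average |  |

| run | time / min | target / % | cross product / % | side product / % |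
|---|---|---|---|---|
| blue | 8.00 | 15.3 | 13.7 | 5.5 |
| blue | 15.0 | 19.5 | 20.3 | 9.9 |
| blue | 25.0 | 20.4 | 26.3 | 15.8 |
| blue | 30.0 | 20.3 | 28.4 | 19.6 |
| blue | 40.0 | 18.9 | 32.1 | 22.8 |
| blue | 50.0 | 17.7 | 33.7 | 26.8 |
| ochre | 12.0 | 17.1 | 25.0 | 6.8 |
| ochre | 25.0 | 18.1 | 34.6 | 13.8 |
| ochre | 40.0 | 17.4 | 41.2 | 19.1 |
| ochre | 50.0 | 16.5 | 44.7 | 21.0 |
| ochre | 60.0 | 15.8 | 46.6 | 22.3 |
| ochre | 80.0 | 14.2 | 49.1 | 26.6 |
| ochre | 90.0 | 13.8 | 50.7 | 27.0 |
| amber | 5.00 | 11.4 | 19.0 | 2.0 |
| amber | 15.0 | 15.0 | 39.7 | 7.6 |
| amber | 25.0 | 15.4 | 49.6 | 10.0 |
| amber | 40.0 | 14.4 | 57.4 | 14.2 |
| amber | 50.0 | 14.0 | 61.3 | 14.9 |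
| amber | 80.0 | 13.7 | 66.6 | 16.6 |
| amber | 90.0 | 12.6 | 66.1 | 17.3 |

(each reading ± 0.5 percentage points)

1. the set-up with the highest share of target in all that became target or cross product or side product, at the outlet or at the end ("none" if the first two lie within 2 percentage points) (Friday's / Thursday's / Saturday's / Monday's / none)
2. share of target in all that became target or cross product or side product, at the outlet or at the end, Friday's
3. share of target in all that became target or cross product or side product, at the outlet or at the end, Thursday's
4. share of target in all that became target or cross product or side product, at the outlet or at the end, Saturday's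
5. share of target in all that became target or cross product or side product, at the outlet or at the end, Monday's

- percent here means starting material units held: one side product counts as two
- the stated concentrations are those of everything mixed, before any reaction; amounts are the same in each set-up
- steps thought possible: starting material + partner -> target; second substrate + partner -> second product; starting material + second substrate -> cross product; partner -> decomposed reagent; starting material + target -> side product; second substrate <-> dormant form
- the feed brings no volume worth counting
- the earlier runs were made in a closed, stirred flask

**Hand chain.** In blue, target made reads 30.1 % at 30.0 min and 31.1 % at 50.0 min, so partner's working time is taken as the first 30.0 min. Over it, Thursday's holds on average 0.00833 M of second substrate. With partner taken at half its charge, the split is 4.31. Blue's late pace of cross product, carried through the remaining time, adds 15.9 %. Thursday's split is then 1.35.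

**Weak link.** That reckoning keeps blue's target made, but thin second substrate should leave more partner for starting material. Blue's partner not turned into target is 0.0144 M. Guessing that half of it is regained gives 45.5 % target made and a split of 1.72. That stands above blue's last 0.923, and blue has Saturday's recipe, so this reckoning puts Thursday's ahead of Saturday's; it gives no split for Friday's or Monday's.

**The forecast.** The forecast names Thursday's, at 20 % (16.5 % to 24 %), against 12.5 % for Friday's, 15.3 % for Saturday's and 16.3 % for Monday's. Its ground for Thursday's is that “partner meets concentrated starting material with little second substrate present”.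

**The flask.** The best is Thursday's: Friday's 14.0 %, Thursday's 20.2 %, Saturday's 16.8 %, Monday's 16.4 %.

    starting material + partner → target (k = 1.30 M⁻¹ min⁻¹)
    second substrate + partner → second product (k = 0.640 M⁻¹ min⁻¹)
    starting material + second substrate → cross product (k = 0.480 M⁻¹ min⁻¹)
    partner → decomposed reagent (k = 0.0100 min⁻¹)
    starting material + target → side product (k = 0.740 M⁻¹ min⁻¹)
    second substrate ⇌ dormant form (K = 15.0, k = 0.00300 min⁻¹)

**What stands.** Thursday's ends with a split of 2.19, above Saturday's 0.808, though of Thursday's target made, 25.3 % stands spent in side product, half of that product's figure, more than the 17.8 % still free as target. In Friday's, at 0.197 h, cross product already uses starting material at 0.80 of target's rate, a split of 1.25, below the 1.44 that the factor gives for the charged ratio. Friday's split ends at 0.492.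

The numbers in the tables come from a simulation with made-up constants; scatter was added.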